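**Retrosynthetic overview**
- The 5α-hydroxyl and the 4(15)-methylene come last, from a Schenck ene reaction (singlet oxygen) on the Δ4-decalin.
- Ring B is closed at C7–C8 by intramolecular allylboration of a C8 aldehyde with a 2-(methoxycarbonyl)allylboronate, followed by 8-O-acetylation.
- Key union at C5–C6: linear-selective Negishi coupling of a ring-A enol triflate (C1–C5, C8–C10, C14, C15, angelate) with an allylzinc that also carries the allylboronate (C6, C7, C11–C13, OMe).
- The enol triflate comes from 2-methylcyclohexenone (Pd-catalysed decarboxylative asymmetric allylation for C10, Cu-catalysed asymmetric β-borylation for C3); the allylzinc comes from butenediol and methyl acrylate via a Baylis–Hillman adduct.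
- Ring order: ring A is present from the first starting material; ring B is formed in the penultimate step.

Assumption: eudesmane numbering (C1–C15) is used for the decalin, and (R)-t-BuPHOX is taken to give the (R)-ketone by analogy with the (S)-ligand/(S)-2-allyl-2-methylcyclohexanone case (otherwise the antipodal ligand is used).

**Step 1**
Reactants: 1 2-methylcyclohex-2-en-1-one
Product: 2 2,6-dimethylcyclohex-2-en-1-one (racemic)
Conditions: LDA, THF, −78 °C; MeI, −78 → 0 °C
Reagents that add atoms: methyl iodide, CI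
Why: Kinetic α′-deprotonation gives the cross-conjugated dienolate, which is C-methylated at C6 (enolate alkylation); the new centre is racemic and is erased in step 2.

**Step 2**
Reactants: 2 2,6-dimethylcyclohex-2-en-1-one
Product: 3 allyl 2,6-dimethylcyclohexa-1,5-dien-1-yl carbonate
Conditions: LDA, TMEDA, THF, −78 °C; allyl chloroformate, −78 → 0 °C
Reagents that add atoms: allyl chloroformate, C=CCOC(Cl)=O
Why: The same α′-enolisation followed by O-acylation (favoured by TMEDA) gives the allyl enol carbonate needed for the Tsuji–Stoltz allylation.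

**Step 3**
Reactants: 3 allyl 2,6-dimethylcyclohexa-1,5-dien-1-yl carbonate
Product: 4 (6R)-6-allyl-2,6-dimethylcyclohex-2-en-1-one
Conditions: Pd2(dba)3 (2.5 mol%), (R)-t-BuPHOX (6.25 mol%), THF, 25 °C
Reagents that add atoms: none
Why: Pd-catalysed decarboxylative asymmetric allylic alkylation (Tsuji–Trost/Stoltz) recombines the π-allyl–Pd cation and the tetrasubstituted enolate inside the chiral PHOX pocket and sets the quaternary centre (6R, the future C10; expected ca. 85–90% ee).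

**Step 4**
Reactants: 4 (6R)-6-allyl-2,6-dimethylcyclohex-2-en-1-one
Product: 6 (3S,6R)-6-allyl-3-hydroxy-2,6-dimethylcyclohexan-1-one (C2 epimers), via (3S,6R)-6-allyl-2,6-dimethyl-3-(4,4,5,5-tetramethyl-1,3,2-dioxaborolan-2-yl)cyclohexan-1-one 5 (not isolated)
Conditions: B2pin2, CuCl (5 mol%), NaOt-Bu (6 mol%), Josiphos (5 mol%), MeOH (2 equiv), THF, 23 °C; then NaBO3·4H2O, THF/H2O, 23 °C
Reagents that add atoms: sodium perborate, [Na+].[O-]OB=O
Why: Cu-catalysed asymmetric conjugate borylation places boron on C3 syn to the C6 methyl under ligand control (ligand enantiomer chosen accordingly), and perborate oxidation of the C–B bond proceeds with retention to the 3S alcohol; the α-carbon C2 is an epimer mixture that disappears in step 7.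

**Step 5**
Reactants: 7 angelic acid, (2Z)-2-methylbut-2-enoic acid (2 equiv)
Product: 8 angelic anhydride
Conditions: DCC (0.5 equiv), CH2Cl2, 0 → 23 °C
Reagents that add atoms: none
Why: Carbodiimide dehydration of two acid molecules gives the symmetrical anhydride without base, so the Z double bond is not isomerised.

**Step 6**
Reactants: 6 (3S,6R)-6-allyl-3-hydroxy-2,6-dimethylcyclohexan-1-one; 8 angelic anhydride
Product: 9 (1S,4R)-4-allyl-2,4-dimethyl-3-oxocyclohexyl (2Z)-2-methylbut-2-enoate (C2 epimers)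
Conditions: DMAP (0.1 equiv), pyridine, CH2Cl2, 0 → 23 °C
Reagents that add atoms: none
Why: DMAP-catalysed acyl transfer esterifies the secondary alcohol at low temperature, which avoids angelate-to-tiglate isomerisation and β-elimination of the β-acyloxy ketone.

**Step 7**
Reactants: 9 (1S,4R)-4-allyl-2,4-dimethyl-3-oxocyclohexyl (2Z)-2-methylbut-2-enoate
Product: 10 (3S,6R)-6-allyl-2,6-dimethyl-3-[(2Z)-2-methylbut-2-enoyloxy]cyclohex-1-en-1-yl trifluoromethanesulfonate
Conditions: Tf2O, 2,6-di-tert-butyl-4-methylpyridine, CH2Cl2, 0 → 23 °C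
Reagents that add atoms: trifluoromethanesulfonic anhydride, O=S(=O)(OS(=O)(=O)C(F)(F)F)C(F)(F)F
Why: Base-free O-triflation of the ketone (Stang conditions) and loss of its only α-proton gives the tetrasubstituted enol triflate regiospecifically and removes the epimeric centre, while C3 and the quaternary carbon are untouched.

**Step 8**
Reactants: 10 (3S,6R)-6-allyl-2,6-dimethyl-3-[(2Z)-2-methylbut-2-enoyloxy]cyclohex-1-en-1-yl trifluoromethanesulfonate
Product: 11 (3S,6R)-2,6-dimethyl-3-[(2Z)-2-methylbut-2-enoyloxy]-6-(2-oxoethyl)cyclohex-1-en-1-yl trifluoromethanesulfonate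
Conditions: OsO4 (2 mol%), NaIO4, 2,6-lutidine, dioxane/H2O (3:1), 23 °C
Reagents that add atoms: sodium periodate, [Na+].[O-]I(=O)(=O)=O (oxygen relayed by catalytic OsO4)
Why: Lemieux–Johnson oxidation cleaves only the electron-rich monosubstituted alkene; the enol triflate and angelate double bonds are electron-poor and hindered.

**Step 9**
Reactants: 11 (3S,6R)-2,6-dimethyl-3-[(2Z)-2-methylbut-2-enoyloxy]-6-(2-oxoethyl)cyclohex-1-en-1-yl trifluoromethanesulfonate
Product: 12 (3S,6R)-6-(2,2-dimethoxyethyl)-2,6-dimethyl-3-[(2Z)-2-methylbut-2-enoyloxy]cyclohex-1-en-1-yl trifluoromethanesulfonate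
Conditions: HC(OMe)3, PPTS (5 mol%), MeOH, 23 °C
Reagents that add atoms: trimethyl orthoformate, COC(OC)OC; methanol, CO
Why: Acid-catalysed acetalisation masks the aldehyde (the future C8) so that it survives the allylzinc coupling.

**Step 10**
Reactants: 13 (2Z)-but-2-ene-1,4-diol
Product: 14 (2Z)-1,4-bis(tert-butyldimethylsilyloxy)but-2-ene
Conditions: TBSCl (2.2 equiv), imidazole, DMF, 23 °C
Reagents that add atoms: tert-butyldimethylsilyl chloride, CC(C)(C)[Si](C)(C)Cl
Why: Standard silyl protection of both primary alcohols before the alkene is cleaved.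

**Step 11**
Reactants: 14 (2Z)-1,4-bis(tert-butyldimethylsilyloxy)but-2-ene
Product: 16 (tert-butyldimethylsilyloxy)acetaldehyde, via 3,5-bis[(tert-butyldimethylsilyloxy)methyl]-1,2,4-trioxolane 15 (not isolated)
Conditions: O3, CH2Cl2, −78 °C; then Me2S, −78 → 23 °C
Reagents that add atoms: ozone, [O-][O+]=O
Why: Ozonolysis with reductive work-up of the symmetrical alkene gives two equivalents of the protected glycolaldehyde.

**Step 12**
Reactants: 16 (tert-butyldimethylsilyloxy)acetaldehyde; 17 methyl acrylate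
Product: 18 methyl 4-(tert-butyldimethylsilyloxy)-3-hydroxy-2-methylidenebutanoate (racemic)
Conditions: DABCO (0.5 equiv), excess 17, neat, 23 °C, 3–5 d
Reagents that add atoms: none
Why: Morita–Baylis–Hillman reaction joins the acrylate α-carbon (the future C11) to the aldehyde carbon (the future C7); the racemic carbinol centre is removed in step 14.

**Step 13**
Reactants: 18 methyl 4-(tert-butyldimethylsilyloxy)-3-hydroxy-2-methylidenebutanoate
Product: 19 methyl 3-acetoxy-4-(tert-butyldimethylsilyloxy)-2-methylidenebutanoate (racemic)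
Conditions: Ac2O, Et3N, DMAP (cat.), CH2Cl2, 0 °C
Reagents that add atoms: acetic anhydride, CC(=O)OC(C)=O
Why: Acetylation turns the allylic hydroxyl into a leaving group for π-allyl formation.

**Step 14**
Reactants: 19 methyl 3-acetoxy-4-(tert-butyldimethylsilyloxy)-2-methylidenebutanoate
Product: 20 methyl (2E)-4-(tert-butyldimethylsilyloxy)-2-[(4,4,5,5-tetramethyl-1,3,2-dioxaborolan-2-yl)methyl]but-2-enoate
Conditions: B2pin2, Pd2(dba)3 (2.5 mol%), DMF, 50 °C
Reagents that add atoms: bis(pinacolato)diboron, CC1(C)OB(OC1(C)C)B1OC(C)(C)C(C)(C)O1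
Why: Pd-catalysed Miyaura-type borylation of the Baylis–Hillman acetate via a π-allyl complex puts boron on the primary carbon and gives the trisubstituted E-alkene (ester trans to CH2OTBS), as is usual for SN2′ substitution of such esters.

**Step 15**
Reactants: 20 methyl (2E)-4-(tert-butyldimethylsilyloxy)-2-[(pinacolboryl)methyl]but-2-enoate
Product: 21 methyl (2E)-4-hydroxy-2-[(4,4,5,5-tetramethyl-1,3,2-dioxaborolan-2-yl)methyl]but-2-enoate
Conditions: AcOH/THF/H2O (3:1:1), 23 °C
Reagents that add atoms: none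
Why: Mild acidic desilylation frees the primary alcohol; the E geometry keeps it away from the ester, so no butenolide forms, and the ester-deactivated allylboronate survives.

**Step 16**
Reactants: 21 methyl (2E)-4-hydroxy-2-[(pinacolboryl)methyl]but-2-enoate
Product: 22 methyl (2E)-4-chloro-2-[(4,4,5,5-tetramethyl-1,3,2-dioxaborolan-2-yl)methyl]but-2-enoate
Conditions: NCS, PPh3, CH2Cl2, −20 → 0 °C
Reagents that add atoms: N-chlorosuccinimide, O=C1CCC(=O)N1Cl
Why: Appel-type chlorination converts the primary allylic alcohol into the chloride by SN2 without touching the allylboronate or the ester.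

**Step 17**
Reactants: 22 methyl (2E)-4-chloro-2-[(pinacolboryl)methyl]but-2-enoate; 12 (3S,6R)-6-(2,2-dimethoxyethyl)-2,6-dimethyl-3-[(2Z)-2-methylbut-2-enoyloxy]cyclohex-1-en-1-yl trifluoromethanesulfonate
Product: 24 methyl (2E)-4-{(3S,6R)-6-(2,2-dimethoxyethyl)-2,6-dimethyl-3-[(2Z)-2-methylbut-2-enoyloxy]cyclohex-1-en-1-yl}-2-[(4,4,5,5-tetramethyl-1,3,2-dioxaborolan-2-yl)methyl]but-2-enoate, via chloro[(2E)-3-(methoxycarbonyl)-4-(pinacolboryl)but-2-en-1-yl]zinc 23 (not isolated)
Conditions: Zn dust, LiCl, THF, 0 → 23 °C; then 12, Pd(OAc)2 (3 mol%), CPhos (6 mol%), THF, 23 → 40 °C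
Reagents that add atoms: none
Why: Zinc insertion gives the allylzinc (a zinc dienolate), which in a linear-selective Negishi coupling is vinylated at its unsubstituted CH2 terminus by the enol triflate, forming the C5–C6 bond and joining the two fragments; the allylboronate, acetal and esters are spectators and no stereocentre is touched.

**Step 18**
Reactants: 24 methyl (2E)-4-{(3S,6R)-6-(2,2-dimethoxyethyl)-2,6-dimethyl-3-[(2Z)-2-methylbut-2-enoyloxy]cyclohex-1-en-1-yl}-2-[(pinacolboryl)methyl]but-2-enoate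
Product: 28 methyl (3S,7R,8R,10R)-8-acetoxy-3-angeloyloxyeudesma-4,11(13)-dien-12-oate, via methyl (2E)-4-{(3S,6R)-2,6-dimethyl-3-[(2Z)-2-methylbut-2-enoyloxy]-6-(2-oxoethyl)cyclohex-1-en-1-yl}-2-[(pinacolboryl)methyl]but-2-enoate 25 (not isolated), via methyl (3S,7R,8R,10R)-3-angeloyloxy-8-(pinacolboryloxy)eudesma-4,11(13)-dien-12-oate 26 (not isolated), via methyl (3S,7R,8R,10R)-3-angeloyloxy-8-hydroxyeudesma-4,11(13)-dien-12-oate 27 (not isolated)
Conditions: PPTS (0.2 equiv), acetone/H2O (9:1), 45 °C; evaporate; then Ac2O, pyridine, DMAP (cat.), CH2Cl2, 0 → 23 °C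
Reagents that add atoms: water, O; acetic anhydride, CC(=O)OC(C)=O
Why: Acetal hydrolysis frees the aldehyde, which undergoes intramolecular allylboration through a closed chair (Zimmerman–Traxler) transition state: the ring-tethered substituent cis to CH2B gives the syn (cis) C7/C8 pair, and an equatorial acrylate arm with axial O–B on the forming ring B gives 7R,8R; the crude alcohol is acetylated at once to forestall lactonisation.

**Step 19**
Reactants: 28 methyl (3S,7R,8R,10R)-8-acetoxy-3-angeloyloxyeudesma-4,11(13)-dien-12-oate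
Product: 30 methyl (3S,5S,7R,8R,10R)-8-acetoxy-3-angeloyloxy-5-hydroxyeudesma-4(15),11(13)-dien-12-oate (target), via methyl (3S,5S,7R,8R,10R)-8-acetoxy-3-angeloyloxy-5-hydroperoxyeudesma-4(15),11(13)-dien-12-oate 29 (not isolated)
Conditions: O2, tetraphenylporphyrin (1 mol%), visible light, CH2Cl2, −20 °C; then PPh3, −20 → 23 °C
Reagents that add atoms: oxygen, O=O
Why: Schenck ene reaction: singlet oxygen attacks the electron-rich tetrasubstituted Δ4 alkene from the α-face (anti to the C10 methyl and the 3β-ester) and abstracts a C15 methyl hydrogen, giving the 5α-hydroperoxide with the 4(15)-alkene, which PPh3 reduces to the 5S alcohol; the acrylate and angelate alkenes are electron-poor and inert.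

**Compound list**
1 | 2-methylcyclohex-2-en-1-one | CC1=CCCCC1=O | starting material
2 | 2,6-dimethylcyclohex-2-en-1-one (racemic) | CC1=CCCC(C)C1=O | intermediate
3 | allyl 2,6-dimethylcyclohexa-1,5-dien-1-yl carbonate | C=CCOC(=O)OC1=C(C)CCC=C1C | intermediate
4 | (6R)-6-allyl-2,6-dimethylcyclohex-2-en-1-one | C=CC[C@@]1(C)CCC=C(C)C1=O | intermediate
5 | (3S,6R)-6-allyl-2,6-dimethyl-3-(4,4,5,5-tetramethyl-1,3,2-dioxaborolan-2-yl)cyclohexan-1-one (C2 epimers) | C=CC[C@@]1(C)CC[C@H](B2OC(C)(C)C(C)(C)O2)C(C)C1=O | intermediate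
6 | (3S,6R)-6-allyl-3-hydroxy-2,6-dimethylcyclohexan-1-one (C2 epimers) | C=CC[C@@]1(C)CC[C@H](O)C(C)C1=O | intermediate
7 | angelic acid, (2Z)-2-methylbut-2-enoic acid | C/C=C(/C)C(=O)O | starting material
8 | angelic anhydride, (2Z)-2-methylbut-2-enoic anhydride | C/C=C(/C)C(=O)OC(=O)/C(C)=C\C | intermediate
9 | (1S,4R)-4-allyl-2,4-dimethyl-3-oxocyclohexyl (2Z)-2-methylbut-2-enoate (C2 epimers) | C=CC[C@@]1(C)CC[C@H](OC(=O)/C(C)=C\C)C(C)C1=O | intermediate
10 | (3S,6R)-6-allyl-2,6-dimethyl-3-[(2Z)-2-methylbut-2-enoyloxy]cyclohex-1-en-1-yl trifluoromethanesulfonate | C=CC[C@@]1(C)CC[C@H](OC(=O)/C(C)=C\C)C(C)=C1OS(=O)(=O)C(F)(F)F | intermediate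
11 | (3S,6R)-2,6-dimethyl-3-[(2Z)-2-methylbut-2-enoyloxy]-6-(2-oxoethyl)cyclohex-1-en-1-yl trifluoromethanesulfonate | O=CC[C@@]1(C)CC[C@H](OC(=O)/C(C)=C\C)C(C)=C1OS(=O)(=O)C(F)(F)F | intermediate
12 | (3S,6R)-6-(2,2-dimethoxyethyl)-2,6-dimethyl-3-[(2Z)-2-methylbut-2-enoyloxy]cyclohex-1-en-1-yl trifluoromethanesulfonate | COC(OC)C[C@@]1(C)CC[C@H](OC(=O)/C(C)=C\C)C(C)=C1OS(=O)(=O)C(F)(F)F | intermediate
13 | (2Z)-but-2-ene-1,4-diol | OC/C=C\CO | starting material
14 | (2Z)-1,4-bis(tert-butyldimethylsilyloxy)but-2-ene | CC(C)(C)[Si](C)(C)OC/C=C\CO[Si](C)(C)C(C)(C)C | intermediate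
15 | 3,5-bis[(tert-butyldimethylsilyloxy)methyl]-1,2,4-trioxolane (ozonide) | CC(C)(C)[Si](C)(C)OCC1OOC(CO[Si](C)(C)C(C)(C)C)O1 | intermediate
16 | (tert-butyldimethylsilyloxy)acetaldehyde | CC(C)(C)[Si](C)(C)OCC=O | intermediate
17 | methyl acrylate | C=CC(=O)OC | starting material
18 | methyl 4-(tert-butyldimethylsilyloxy)-3-hydroxy-2-methylidenebutanoate (racemic) | C=C(C(=O)OC)C(O)CO[Si](C)(C)C(C)(C)C | intermediate
19 | methyl 3-acetoxy-4-(tert-butyldimethylsilyloxy)-2-methylidenebutanoate (racemic) | C=C(C(=O)OC)C(OC(C)=O)CO[Si](C)(C)C(C)(C)C | intermediate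
20 | methyl (2E)-4-(tert-butyldimethylsilyloxy)-2-[(4,4,5,5-tetramethyl-1,3,2-dioxaborolan-2-yl)methyl]but-2-enoate | COC(=O)/C(CB1OC(C)(C)C(C)(C)O1)=C/CO[Si](C)(C)C(C)(C)C | intermediate
21 | methyl (2E)-4-hydroxy-2-[(4,4,5,5-tetramethyl-1,3,2-dioxaborolan-2-yl)methyl]but-2-enoate | COC(=O)/C(CB1OC(C)(C)C(C)(C)O1)=C/CO | intermediate
22 | methyl (2E)-4-chloro-2-[(4,4,5,5-tetramethyl-1,3,2-dioxaborolan-2-yl)methyl]but-2-enoate | COC(=O)/C(CB1OC(C)(C)C(C)(C)O1)=C/CCl | intermediate
23 | chloro[(2E)-3-(methoxycarbonyl)-4-(4,4,5,5-tetramethyl-1,3,2-dioxaborolan-2-yl)but-2-en-1-yl]zinc | COC(=O)/C(CB1OC(C)(C)C(C)(C)O1)=C/C[Zn]Cl | intermediate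
24 | methyl (2E)-4-{(3S,6R)-6-(2,2-dimethoxyethyl)-2,6-dimethyl-3-[(2Z)-2-methylbut-2-enoyloxy]cyclohex-1-en-1-yl}-2-[(4,4,5,5-tetramethyl-1,3,2-dioxaborolan-2-yl)methyl]but-2-enoate | COC(OC)C[C@@]1(C)CC[C@H](OC(=O)/C(C)=C\C)C(C)=C1C/C=C(\CB2OC(C)(C)C(C)(C)O2)C(=O)OC | intermediate
25 | methyl (2E)-4-{(3S,6R)-2,6-dimethyl-3-[(2Z)-2-methylbut-2-enoyloxy]-6-(2-oxoethyl)cyclohex-1-en-1-yl}-2-[(4,4,5,5-tetramethyl-1,3,2-dioxaborolan-2-yl)methyl]but-2-enoate | O=CC[C@@]1(C)CC[C@H](OC(=O)/C(C)=C\C)C(C)=C1C/C=C(\CB2OC(C)(C)C(C)(C)O2)C(=O)OC | intermediate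
26 | methyl (3S,7R,8R,10R)-3-angeloyloxy-8-(4,4,5,5-tetramethyl-1,3,2-dioxaborolan-2-yloxy)eudesma-4,11(13)-dien-12-oate (3β,7β,8β,10β-Me) | C=C(C(=O)OC)[C@H]1CC2=C(C)[C@@H](OC(=O)/C(C)=C\C)CC[C@]2(C)C[C@H]1OB3OC(C)(C)C(C)(C)O3 | intermediate
27 | methyl (3S,7R,8R,10R)-3-angeloyloxy-8-hydroxyeudesma-4,11(13)-dien-12-oate | C=C(C(=O)OC)[C@H]1CC2=C(C)[C@@H](OC(=O)/C(C)=C\C)CC[C@]2(C)C[C@H]1O | intermediate
28 | methyl (3S,7R,8R,10R)-8-acetoxy-3-angeloyloxyeudesma-4,11(13)-dien-12-oate | C=C(C(=O)OC)[C@H]1CC2=C(C)[C@@H](OC(=O)/C(C)=C\C)CC[C@]2(C)C[C@H]1OC(C)=O | intermediate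
29 | methyl (3S,5S,7R,8R,10R)-8-acetoxy-3-angeloyloxy-5-hydroperoxyeudesma-4(15),11(13)-dien-12-oate | C=C(C(=O)OC)[C@H]1C[C@@]2(OO)C(=C)[C@@H](OC(=O)/C(C)=C\C)CC[C@]2(C)C[C@H]1OC(C)=O | intermediate
30 | methyl (3S,5S,7R,8R,10R)-8-acetoxy-3-angeloyloxy-5-hydroxyeudesma-4(15),11(13)-dien-12-oate (CNP0179024.1) | C=C(C(=O)OC)[C@H]1C[C@@]2(O)C(=C)[C@@H](OC(=O)/C(C)=C\C)CC[C@]2(C)C[C@H]1OC(C)=O | target

**Step count**
Total step count: 19. Longest linear sequence: 11 steps (steps 1–4, 6–9, 17–19).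

**Steps most likely to fail, with fallbacks**

Step 17 (Negishi union) is the first risk: the enol triflate is tetrasubstituted and flanked by a quaternary carbon, and the ester-substituted allylzinc may couple slowly or homocouple. The fallback builds the same C5–C6–C7=C11 unit by cross-metathesis instead. It sets out from 12: Stille allylation (allyltributylstannane, Pd2(dba)3, AsPh3, LiCl, NMP, 60 °C) gives (1S,4R)-4-(2,2-dimethoxyethyl)-2,4-dimethyl-3-(prop-2-en-1-yl)cyclohex-2-en-1-yl (2Z)-2-methylbut-2-enoate F1. Cross-metathesis of its terminal alkene (Hoveyda–Grubbs II, CH2Cl2, 40 °C) with methyl 2-[(4,4,5,5-tetramethyl-1,3,2-dioxaborolan-2-yl)methyl]prop-2-enoate F2 (one step from commercial methyl 2-(bromomethyl)acrylate, B2pin2, CuCl, KOt-Bu) gives the E-enoate, and the route is rejoined at 24.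

Step 18 (ring-B closure) is the second risk, and the most serious one. Because C5 is still sp2, the alternative chair with the acrylate arm axial and the oxygen equatorial is not strongly disfavoured, so the 7α,8α-cis isomer may compete or dominate; the hydroxy ester 27 may also lactonise before acetylation. The fallback changes the ring-closing reaction to a metal-mediated Barbier cyclisation, whose metal can be varied. It sets out from 24: oxidation of the C–B bond (NaBO3·4H2O, THF/H2O) gives methyl (2E)-4-{(3S,6R)-6-(2,2-dimethoxyethyl)-2,6-dimethyl-3-[(2Z)-2-methylbut-2-enoyloxy]cyclohex-1-en-1-yl}-2-(hydroxymethyl)but-2-enoate F3. Appel bromination (CBr4, PPh3) gives methyl (2Z)-2-(bromomethyl)-4-{(3S,6R)-6-(2,2-dimethoxyethyl)-2,6-dimethyl-3-[(2Z)-2-methylbut-2-enoyloxy]cyclohex-1-en-1-yl}but-2-enoate F4. Acetal hydrolysis (PPTS, aqueous acetone) gives methyl (2Z)-2-(bromomethyl)-4-{(3S,6R)-2,6-dimethyl-3-[(2Z)-2-methylbut-2-enoyloxy]-6-(2-oxoethyl)cyclohex-1-en-1-yl}but-2-enoate F5. Indium-mediated intramolecular Barbier reaction (In, THF/H2O, 23 °C; Zn or CrCl2 as further options) then closes ring B through a metal-bridged chair, and the route is rejoined at 27, which is acetylated to 28 as in step 18.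

Step 19 (Schenck ene) is the third risk: hydrogen abstraction from C6 (giving the 4-hydroperoxy-5-ene) or attack on the β-face would erode the yield. The fallback replaces the ene reaction by dihydroxylation and dehydration. It sets out from 28: α-face dihydroxylation of the Δ4 alkene (OsO4, pyridine, then NaHSO3) gives methyl (3S,7R,8R,10R)-8-acetoxy-3-angeloyloxy-4α,5α-dihydroxyeudesm-11(13)-en-12-oate F6. Selective dehydration of the less hindered C4 tertiary hydroxyl toward the methyl group (Burgess reagent, toluene, 50 °C) gives the 4(15)-alkene with the 5α-hydroxyl retained, and the route is rejoined at 30.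

**Further compounds**
F1 | step 17 | (1S,4R)-4-(2,2-dimethoxyethyl)-2,4-dimethyl-3-(prop-2-en-1-yl)cyclohex-2-en-1-yl (2Z)-2-methylbut-2-enoate | COC(OC)C[C@@]1(C)CC[C@H](OC(=O)/C(C)=C\C)C(C)=C1CC=C
F2 | step 17 | methyl 2-[(4,4,5,5-tetramethyl-1,3,2-dioxaborolan-2-yl)methyl]prop-2-enoate | C=C(CB1OC(C)(C)C(C)(C)O1)C(=O)OC
F3 | step 18 | methyl (2E)-4-{(3S,6R)-6-(2,2-dimethoxyethyl)-2,6-dimethyl-3-[(2Z)-2-methylbut-2-enoyloxy]cyclohex-1-en-1-yl}-2-(hydroxymethyl)but-2-enoate | COC(OC)C[C@@]1(C)CC[C@H](OC(=O)/C(C)=C\C)C(C)=C1C/C=C(\CO)C(=O)OC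
F4 | step 18 | methyl (2Z)-2-(bromomethyl)-4-{(3S,6R)-6-(2,2-dimethoxyethyl)-2,6-dimethyl-3-[(2Z)-2-methylbut-2-enoyloxy]cyclohex-1-en-1-yl}but-2-enoate | COC(OC)C[C@@]1(C)CC[C@H](OC(=O)/C(C)=C\C)C(C)=C1C/C=C(\CBr)C(=O)OC
F5 | step 18 | methyl (2Z)-2-(bromomethyl)-4-{(3S,6R)-2,6-dimethyl-3-[(2Z)-2-methylbut-2-enoyloxy]-6-(2-oxoethyl)cyclohex-1-en-1-yl}but-2-enoate | O=CC[C@@]1(C)CC[C@H](OC(=O)/C(C)=C\C)C(C)=C1C/C=C(\CBr)C(=O)OC
F6 | step 19 | methyl (3S,7R,8R,10R)-8-acetoxy-3-angeloyloxy-4α,5α-dihydroxyeudesm-11(13)-en-12-oate | C=C(C(=O)OC)[C@H]1C[C@@]2(O)[C@](C)(O)[C@@H](OC(=O)/C(C)=C\C)CC[C@]2(C)C[C@H]1OC(C)=O
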